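**Plan**
- Retrosynthesis: the three oxygen functions are first traced back (C9–OH and C9'–OH to ethyl esters, the ring A phenol to its acetate); then the ether bond C8–O4' and the carbon–carbon bond C7–C8 are cut together.
- Enabling feature: C8 carries, beside its hydrogen, three different bonds, to the carbinol carbon C7 on ring A, to C9 and to the ether oxygen O4' on ring B. It can therefore enter as the carbene carbon of a diazoacetate (C8 plus C9) that takes up the ring B phenol oxygen and then the ring A aldehyde carbon.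
- Forward: sinapic acid is esterified; its ethyl ester, ethyl diazoacetate and vanillin acetate are united in one flask, joining ring A, the C7–C8–C9 chain and ring B without closing a ring; one global hydride reduction ends the route.
- Stereochemistry: C7 and C8 (7R,8R, threo) are both created in the three-component step, C7 by a chiral Lewis acid made from Zr(OtBu)4 and BINOL on the aldehyde, C8 by the syn course of the aldol trapping. The E alkene is that of sinapic acid.

Key step: step 2

Assumption: (R)-BINOL is written for the zirconium catalyst on the working hypothesis that it leaves the Si face of the bound aldehyde open; as the sense of induction of this new step cannot be taken from precedent, the ligand antipode would be used instead if the first run pointed the other way.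

Step 1
Reactants: 1 sinapic acid
Product: 2 ethyl (E)-sinapate [ethyl (E)-3-(4-hydroxy-3,5-dimethoxyphenyl)prop-2-enoate]
Conditions: EtOH, H2SO4 (cat.), reflux
Reagents that add atoms: ethanol, CCO
Why: Fischer esterification in excess ethanol should drive the acid-catalysed acyl substitution to the ethyl ester, while the phenol, the methyl ethers and the E alkene are inert.

Step 2
Reactants: 2 ethyl (E)-sinapate; 3 ethyl diazoacetate; 4 vanillin acetate (4-formyl-2-methoxyphenyl acetate)
Product: 6 ethyl (2S,3R)-3-(4-acetoxy-3-methoxyphenyl)-2-{4-[(E)-3-ethoxy-3-oxoprop-1-en-1-yl]-2,6-dimethoxyphenoxy}-3-hydroxypropanoate, via oxonium ylide 5 (not isolated)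
Conditions: Rh2(OAc)4 (2 mol%), Zr(OtBu)4/(R)-BINOL (15 mol%), 4 Å MS, CH2Cl2, 0 °C → rt; 3 (1.5 equiv) added slowly by syringe pump to 2 (1 equiv) and 4 (1.5 equiv)
Reagents that add atoms: none
Why: Proposed new method: Rh2(OAc)4 should decompose 3 to a metal-bound carbene that is captured by the phenolic oxygen of 2 to give the protic oxonium ylide 5, which behaves as the enol form of the corresponding aryloxyacetate and should add as a carbon nucleophile to aldehyde 4 held on the Lewis acid made from Zr(OtBu)4 and (R)-BINOL before proton transfer from oxygen to carbon completes a plain O–H insertion, so that C8–O4' and then C7–C8 form in one flask. The closest known reaction type is the aldol-type trapping of oxonium ylides from aryl diazoacetates and alcohols by aldehydes under Rh2(OAc)4 and chiral acid co-catalysis; an acceptor-only diazoacetate with a hindered phenol and this aldehyde class has not been shown. No ring is closed, so no mode of ring closure has to be specified. C7 (3R) is to be controlled by the BINOLate on tetravalent zirconium, which should leave the Si face of the bound aldehyde open, and C8 (2S) by the enolate geometry of 5, whose aryloxy oxygen is held cis to the enolate oxygen by the internal O–H···O bond or by chelation to zirconium, so that a closed chair-like transition state with the aryl group of 4 equatorial gives the syn (threo) pair. The step needs ylide formation at the phenol in preference to cyclopropanation, carbonyl ylide formation and Lewis-acid homologation of the aldehyde, and aldol trapping in preference to proton shift; the ester-deactivated alkene and the acidic, zirconium-exchangeable phenol of 2, the slow addition of 3 and the electron-withdrawing acetoxy group para to the formyl group of 4 are what should secure this.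

Step 3
Reactants: 6 ethyl (2S,3R)-3-(4-acetoxy-3-methoxyphenyl)-2-{4-[(E)-3-ethoxy-3-oxoprop-1-en-1-yl]-2,6-dimethoxyphenoxy}-3-hydroxypropanoate
Product: 7 (1R,2R)-1-(4-hydroxy-3-methoxyphenyl)-2-{4-[(E)-3-hydroxyprop-1-en-1-yl]-2,6-dimethoxyphenoxy}propane-1,3-diol (threo-(7R,8R) target)
Conditions: i-Bu2AlH (9 equiv), CH2Cl2, −78 → 0 °C; then aq. potassium sodium tartrate
Reagents that add atoms: none
Why: Ester reduction with i-Bu2AlH should deliver hydride 1,2 to both ethyl esters (the conjugated one giving the E allylic alcohol) and cleave the aryl acetate reductively, and since no bond at C7 or C8 is touched and no base is present at low temperature, the configuration set in step 2 should be carried through unchanged.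

**Compound list**
1 | sinapic acid, (E)-3-(4-hydroxy-3,5-dimethoxyphenyl)prop-2-enoic acid | COc1cc(/C=C/C(=O)O)cc(OC)c1O | starting material
2 | ethyl (E)-sinapate, ethyl (E)-3-(4-hydroxy-3,5-dimethoxyphenyl)prop-2-enoate | CCOC(=O)/C=C/c1cc(OC)c(O)c(OC)c1 | intermediate
3 | ethyl diazoacetate | CCOC(=O)C=[N+]=[N-] | starting material
4 | vanillin acetate, 4-formyl-2-methoxyphenyl acetate | COc1cc(C=O)ccc1OC(C)=O | starting material
5 | protic oxonium ylide formed in the flask from 2 and the carbene of 3 (hydrogen on the aryl ether oxygen, negative charge on the future C8) | CCOC(=O)[CH-][OH+]c1c(OC)cc(/C=C/C(=O)OCC)cc1OC | intermediate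
6 | ethyl (2S,3R)-3-(4-acetoxy-3-methoxyphenyl)-2-{4-[(E)-3-ethoxy-3-oxoprop-1-en-1-yl]-2,6-dimethoxyphenoxy}-3-hydroxypropanoate | COc1cc([C@@H](O)[C@@H](C(=O)OCC)Oc2c(OC)cc(/C=C/C(=O)OCC)cc2OC)ccc1OC(C)=O | intermediate
7 | (1R,2R)-1-(4-hydroxy-3-methoxyphenyl)-2-{4-[(E)-3-hydroxyprop-1-en-1-yl]-2,6-dimethoxyphenoxy}propane-1,3-diol | COc1cc([C@@H](O)[C@@H](CO)Oc2c(OC)cc(/C=C/CO)cc2OC)ccc1O | target

Total step count: 3
Longest linear sequence: 3 steps (1 → 2 → 6 → 7); 3 and 4 are purchased and enter at step 2.

**Steps most likely to fail**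

Step 2. The proton shift in ylide 5 may outrun the aldol trapping, so that only O–H insertion occurs, or the trapping may proceed with poor syn or facial selectivity. Homologation of the aldehyde by the diazo ester on the Lewis acid and carbene insertion into the BINOL hydroxyls are further drains. The fallback sets out from 2 and comes back to the route at 7, using an auxiliary-controlled aldol of known type. Phenol 2 would be alkylated with tert-butyl bromoacetate (K2CO3, DMF) to tert-butyl 2-{4-[(E)-3-ethoxy-3-oxoprop-1-en-1-yl]-2,6-dimethoxyphenoxy}acetate F1. CF3CO2H in CH2Cl2 would free 2-{4-[(E)-3-ethoxy-3-oxoprop-1-en-1-yl]-2,6-dimethoxyphenoxy}acetic acid F2. This acid would be joined to (S)-4-benzyl-1,3-oxazolidin-2-one (DCC, cat. DMAP, CH2Cl2) to give the imide ethyl (E)-3-(4-{2-[(S)-4-benzyl-2-oxo-1,3-oxazolidin-3-yl]-2-oxoethoxy}-3,5-dimethoxyphenyl)prop-2-enoate F3. Bu2BOTf and i-Pr2NEt (CH2Cl2, −78 → 0 °C) would form in the flask the dibutylboron (Z)-enolate of the imide F4. With aldehyde 4 this would pass through a chair transition state on the face away from the benzyl group to the dibutylboron aldolate F5. Work-up with H2O2 at pH 7 would give the syn aldol (S)-4-benzyl-3-[(2S,3R)-3-(4-acetoxy-3-methoxyphenyl)-2-{4-[(E)-3-ethoxy-3-oxoprop-1-en-1-yl]-2,6-dimethoxyphenoxy}-3-hydroxypropanoyl]-1,3-oxazolidin-2-one F6. LiBH4 (THF, 1 equiv H2O, 0 °C) would remove the auxiliary reductively and cleave the aryl acetate to ethyl (E)-3-(4-{[(1R,2R)-1,3-dihydroxy-1-(4-hydroxy-3-methoxyphenyl)propan-2-yl]oxy}-3,5-dimethoxyphenyl)prop-2-enoate F7. i-Bu2AlH (CH2Cl2, −78 °C) would then reduce the remaining conjugated ester to 7.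

Step 3. The aluminium alkoxide formed at the free C7 hydroxyl may undergo retro-aldol cleavage or epimerisation at C8 before the neighbouring ester is consumed, or reduction of the hindered C9 ester may stall at the aldehyde level. The fallback sets out from 6 and comes back at 7 by masking the carbinol first. TBSOTf and 2,6-lutidine (CH2Cl2, −78 °C) would give ethyl (2S,3R)-3-(4-acetoxy-3-methoxyphenyl)-3-[(tert-butyldimethylsilyl)oxy]-2-{4-[(E)-3-ethoxy-3-oxoprop-1-en-1-yl]-2,6-dimethoxyphenoxy}propanoate F8. i-Bu2AlH (CH2Cl2, −78 → 0 °C) would reduce both esters and the acetate to (2R,3R)-3-[(tert-butyldimethylsilyl)oxy]-3-(4-hydroxy-3-methoxyphenyl)-2-{4-[(E)-3-hydroxyprop-1-en-1-yl]-2,6-dimethoxyphenoxy}propan-1-ol F9. Bu4NF buffered with AcOH (THF, 0 °C) would release 7.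

Step 1. The esterification may stop at its equilibrium position, or the hot acid may add ethanol to, or oligomerise, the electron-rich styrene unit. The fallback sets out from 1 and comes back at 2 by alkylating the carboxylate instead of activating the acid: KHCO3 and EtI in DMF at room temperature should ethylate only the carboxylate, since hydrogen carbonate does not deprotonate the phenol. No new compound is made on the way.

**Further compounds**
F1 | step 2 | tert-butyl 2-{4-[(E)-3-ethoxy-3-oxoprop-1-en-1-yl]-2,6-dimethoxyphenoxy}acetate | CCOC(=O)/C=C/c1cc(OC)c(OCC(=O)OC(C)(C)C)c(OC)c1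
F2 | step 2 | 2-{4-[(E)-3-ethoxy-3-oxoprop-1-en-1-yl]-2,6-dimethoxyphenoxy}acetic acid | CCOC(=O)/C=C/c1cc(OC)c(OCC(=O)O)c(OC)c1
F3 | step 2 | ethyl (E)-3-(4-{2-[(S)-4-benzyl-2-oxo-1,3-oxazolidin-3-yl]-2-oxoethoxy}-3,5-dimethoxyphenyl)prop-2-enoate | CCOC(=O)/C=C/c1cc(OC)c(OCC(=O)N2C(=O)OC[C@@H]2Cc2ccccc2)c(OC)c1
F4 | step 2 | dibutylboron (Z)-enolate of imide F3 (formed in the flask) | CCCCB(CCCC)O/C(=C\Oc1c(OC)cc(/C=C/C(=O)OCC)cc1OC)N1C(=O)OC[C@@H]1Cc1ccccc1
F5 | step 2 | dibutylboron aldolate of F6 (formed in the flask) | COc1cc([C@@H](OB(CCCC)CCCC)[C@@H](C(=O)N2C(=O)OC[C@@H]2Cc2ccccc2)Oc2c(OC)cc(/C=C/C(=O)OCC)cc2OC)ccc1OC(C)=O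
F6 | step 2 | (S)-4-benzyl-3-[(2S,3R)-3-(4-acetoxy-3-methoxyphenyl)-2-{4-[(E)-3-ethoxy-3-oxoprop-1-en-1-yl]-2,6-dimethoxyphenoxy}-3-hydroxypropanoyl]-1,3-oxazolidin-2-one | COc1cc([C@@H](O)[C@@H](C(=O)N2C(=O)OC[C@@H]2Cc2ccccc2)Oc2c(OC)cc(/C=C/C(=O)OCC)cc2OC)ccc1OC(C)=O
F7 | step 2 | ethyl (E)-3-(4-{[(1R,2R)-1,3-dihydroxy-1-(4-hydroxy-3-methoxyphenyl)propan-2-yl]oxy}-3,5-dimethoxyphenyl)prop-2-enoate | COc1cc([C@@H](O)[C@@H](CO)Oc2c(OC)cc(/C=C/C(=O)OCC)cc2OC)ccc1O
F8 | step 3 | ethyl (2S,3R)-3-(4-acetoxy-3-methoxyphenyl)-3-[(tert-butyldimethylsilyl)oxy]-2-{4-[(E)-3-ethoxy-3-oxoprop-1-en-1-yl]-2,6-dimethoxyphenoxy}propanoate | COc1cc([C@@H](O[Si](C)(C)C(C)(C)C)[C@@H](C(=O)OCC)Oc2c(OC)cc(/C=C/C(=O)OCC)cc2OC)ccc1OC(C)=O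
F9 | step 3 | (2R,3R)-3-[(tert-butyldimethylsilyl)oxy]-3-(4-hydroxy-3-methoxyphenyl)-2-{4-[(E)-3-hydroxyprop-1-en-1-yl]-2,6-dimethoxyphenoxy}propan-1-ol | COc1cc([C@@H](O[Si](C)(C)C(C)(C)C)[C@@H](CO)Oc2c(OC)cc(/C=C/CO)cc2OC)ccc1O
F0 | step 1 | none | none
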